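The decalin is cut across ring B at the ring-fusion bond C5–C10 and at the C7=C8 alkene (drimane numbering). The precursor is an acyclic allylic phosphonium salt (C8–C9–C10) tethered through C1–C4 to an enal (C5–C6–C7). On deprotonation, the ylide adds through its γ-carbon C10 to the enal β-carbon C5 (ring A), and after proton transfer an intramolecular Wittig reaction joins C8 to C7 (ring B). The step exploits the 1,3-relationship of the quaternary C10 and the alkene carbon C8 about C9, whose substituent emerges as an exocyclic methylene, the handle for the CH2O–coumarin arm. The C3 stereocentre, from (S)-pantolactone, controls C5 and C10.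

Key step: step 12

Remark: drimane numbering is used throughout (ring A = C1–C5, C10; ring B = C5–C10; C11 = CH2O on C9; C12 = methyl on C8), and TBS = tert-butyldimethylsilyl, PMB = 4-methoxybenzyl. The target has the antipodal (ent-drimane) decalin, hence (S)-pantolactone. Compounds 10–12 and 14–16 are assumed to be carried as mixtures at the C10 carbinol or C8 centre and at the adjacent alkene, all of which are erased in step 12.

Step 1
Reactants: 1 (S)-pantolactone
Product: 2 (2S)-3,3-dimethylbutane-1,2,4-triol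
Conditions: LiAlH4, THF, 0 °C to reflux; aq. NaOH work-up
Reagents that add atoms: none
Why: Hydride reduction of the lactone to the diol leaves the carbinol centre (future C3, the only source of absolute configuration) untouched.

Step 2
Reactants: 2 (2S)-3,3-dimethylbutane-1,2,4-triol
Product: 3 [(2S,4S)-2-(4-methoxyphenyl)-5,5-dimethyl-1,3-dioxan-4-yl]methanol
Conditions: 4-MeOC6H4CH(OMe)2, CSA (cat.), CH2Cl2, rt
Reagents that add atoms: 4-methoxybenzaldehyde dimethyl acetal, COC(OC)c1ccc(OC)cc1
Why: Acid-catalysed transacetalisation under thermodynamic control should favour the six-membered 1,3-dioxane over the dioxolane and place the aryl group and the CH2OH arm both equatorial (cis), which fixes the acetal centre.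

Step 3
Reactants: 3 [(2S,4S)-2-(4-methoxyphenyl)-5,5-dimethyl-1,3-dioxan-4-yl]methanol
Product: 4 (2S,4S)-2-(4-methoxyphenyl)-5,5-dimethyl-1,3-dioxane-4-carbaldehyde
Conditions: Dess–Martin periodinane, NaHCO3, CH2Cl2, 0 °C to rt
Reagents that add atoms: none
Why: Dess–Martin oxidation of the primary alcohol under buffered conditions should give the α-alkoxy aldehyde without epimerisation at C3.

Step 4
Reactants: 4 (2S,4S)-2-(4-methoxyphenyl)-5,5-dimethyl-1,3-dioxane-4-carbaldehyde, 5 B-allyldiisopinocampheylborane of the (+)-α-pinene series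
Product: 6 (1S)-1-[(2S,4S)-2-(4-methoxyphenyl)-5,5-dimethyl-1,3-dioxan-4-yl]but-3-en-1-ol
Conditions: 5, Et2O, −78 °C; then aq. NaOH, H2O2, 0 °C to rt
Reagents that add atoms: none
Why: Brown allylboration through a closed chair transition state, in which the isopinocampheyl groups direct allyl transfer to the Si face of the aldehyde, should set C2 as S (2,3-syn) by reagent control against the opposite Felkin preference of the substrate.

Step 5
Reactants: 6 (1S)-1-[(2S,4S)-2-(4-methoxyphenyl)-5,5-dimethyl-1,3-dioxan-4-yl]but-3-en-1-ol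
Product: 7 tert-butyldimethylsilyl ether of 6
Conditions: TBSOTf, 2,6-lutidine, CH2Cl2, −78 to 0 °C
Reagents that add atoms: tert-butyldimethylsilyl triflate, CC(C)(C)[Si](C)(C)OS(=O)(=O)C(F)(F)F
Why: Silylation of the secondary alcohol with the silyl triflate and a hindered base is aprotic and should spare the acetal.

Step 6
Reactants: 7 tert-butyldimethylsilyl ether of 6
Product: 8 (4S)-4-(tert-butyldimethylsilyloxy)-4-[(2S,4S)-2-(4-methoxyphenyl)-5,5-dimethyl-1,3-dioxan-4-yl]butan-2-one
Conditions: PdCl2 (cat.), Cu(OAc)2 (cat.), O2 (1 atm), DMA/H2O, rt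
Reagents that add atoms: water, O
Why: Wacker–Tsuji oxidation converts the terminal alkene into the methyl ketone (C10 with its methyl) with Markovnikov regioselectivity, and the acetate co-oxidant keeps the medium close to neutral for the acetal.

Step 7
Reactants: 8 methyl ketone, 9 but-2-en-2-ylmagnesium bromide (E/Z mixture)
Product: 10 (6S)-6-(tert-butyldimethylsilyloxy)-6-[(2S,4S)-2-(4-methoxyphenyl)-5,5-dimethyl-1,3-dioxan-4-yl]-3,4-dimethylhex-2-en-4-ol (mixture at the new carbinol centre and the alkene)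
Conditions: 9, THF, −78 to 0 °C; aq. NH4Cl
Reagents that add atoms: none
Why: 1,2-Addition of the alkenyl Grignard reagent to the methyl ketone should give the tertiary allylic alcohol, whose new centre and alkene geometry need no control because both are erased in steps 11 and 12.

Step 8
Reactants: 10 tertiary allylic alcohol with the 4-methoxybenzylidene acetal
Product: 11 (3S,4S)-4-(TBSO)-3-(PMBO)-2,2,6,7-tetramethylnon-7-ene-1,6-diol
Conditions: i-Bu2AlH (excess), CH2Cl2, −78 to 0 °C; aq. potassium sodium tartrate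
Reagents that add atoms: none
Why: Regioselective reductive opening of the 4-methoxybenzylidene acetal: the aluminium hydride coordinates the less hindered primary oxygen, so the PMB ether should stay on the secondary C3 oxygen and the primary C5 alcohol is freed.

Step 9
Reactants: 11 (3S,4S)-4-(TBSO)-3-(PMBO)-2,2,6,7-tetramethylnon-7-ene-1,6-diol
Product: 12 (3S,4S)-4-(TBSO)-6-hydroxy-3-(PMBO)-2,2,6,7-tetramethylnon-7-enal
Conditions: Dess–Martin periodinane, NaHCO3, CH2Cl2, rt
Reagents that add atoms: none
Why: Dess–Martin oxidation of the neopentyl primary alcohol gives the C5 aldehyde, which has no α-hydrogen, while the tertiary allylic alcohol cannot be oxidised.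

Step 10
Reactants: 12 C5 aldehyde, 13 (triphenylphosphoranylidene)acetaldehyde
Product: 14 (2E,5S,6S)-6-(TBSO)-8-hydroxy-5-(PMBO)-4,4,8,9-tetramethylundeca-2,9-dienal
Conditions: 13, toluene, 90 °C
Reagents that add atoms: none
Why: Wittig olefination with the stabilised formyl ylide should give the (E)-enal (C5=C6–C7HO), which cannot enolise because C4 is quaternary.

Step 11
Reactants: 14 enal tertiary allylic alcohol
Product: 15 [(6S,7S,9E)-6-(TBSO)-7-(PMBO)-3,4,8,8-tetramethyl-11-oxoundeca-3,9-dien-2-yl]triphenylphosphonium bromide (Ph3P+ on C8, tetrasubstituted C9=C10 alkene)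
Conditions: PPh3·HBr, CH2Cl2, 0 °C to rt
Reagents that add atoms: triphenylphosphine hydrobromide, [Br-].c1ccc(cc1)[PH+](c1ccccc1)c1ccccc1
Why: Acid-promoted ionisation of the tertiary allylic alcohol and capture of the allyl cation by PPh3 at the less hindered secondary terminus (allylic transposition, the classical preparation of allylic Wittig salts from vinyl carbinols) should give the C8 phosphonium salt.

Step 12
Reactants: 15 allylic phosphonium bromide
Product: 18 (2S,3S,5S,10R)-2-(tert-butyldimethylsilyloxy)-3-(4-methoxybenzyloxy)drima-7,9(11)-diene, via allylic ylide 16 (not isolated), via ring A ylide aldehyde 17 (not isolated)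
Conditions: KOtBu (1.05 equiv), THF, high dilution (slow addition of 15), −40 to 50 °C
Reagents that add atoms: none
Why: Proposed new method: deprotonation at C8 gives the allylic ylide 16, whose γ-carbon C10 adds to the enal β-carbon C5 (6-exo-trig closure of ring A); the aldehyde enolate is then protonated at C6 while the C9 methyl (C11), now γ to a vinylphosphonium, is deprotonated, which regenerates an ylide at C8 (17) that closes ring B by intramolecular Wittig olefination onto the C7 aldehyde (6-exo-trig attack, oxaphosphetane, loss of Ph3PO) to give the C7=C8 and exocyclic C9=C11 alkenes. The closest known reaction type is the [3+3] cyclohexadiene annulation of allylic phosphonium ylides with α,β-unsaturated carbonyl compounds (γ-conjugate addition, proton transfer, intramolecular Wittig), which has not been shown intramolecularly, with an enal acceptor, or with a γ-carbon that carries no hydrogen so that a second γ-position must relay the proton. C5 and C10 are set in the ring A closure by a chair transition state in which the C2 silyloxy group, the C3 PMB ether and the enal arm on C5 are equatorial and the larger C9 arm on C10 is equatorial (methyl axial), so that H5 ends trans to the C10 methyl and cis to H3; the C3 centre from pantolactone is the controlling element. The step needs γ- over α-attack of the ylide and intra- over intermolecular olefination: γ-attack closes a six-membered ring whereas α-attack would need an eight- or ten-membered ring, the enal has no γ-hydrogen, and high dilution suppresses intermolecular Wittig reaction.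

Step 13
Reactants: 18 drima-7,9(11)-diene
Product: 20 (2S,3S,5S,9R,10R)-2-(tert-butyldimethylsilyloxy)-3-(4-methoxybenzyloxy)drim-7-en-11-ol, via B-alkyl-9-BBN adduct 19 (not isolated)
Conditions: 9-BBN, THF, 0 °C to rt; then aq. NaOH, H2O2, 0 °C to rt
Reagents that add atoms: 9-borabicyclo[3.3.1]nonane, B1C2CCCC1CCC2 (boron of 19 only); hydrogen peroxide, OO (oxygen of 20)
Why: Hydroboration–oxidation: the bulky borane should add only to the 1,1-disubstituted exocyclic alkene of the diene, with boron on the terminal C11, and deliver hydrogen to C9 from the face opposite the axial C10 methyl, which sets C9 as R (CH2OH equatorial, cis to the methyl).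

Step 14
Reactants: 20 C11 alcohol, 21 umbelliferone (7-hydroxycoumarin)
Product: 22 7-{[(2S,3S,5S,9R,10R)-2-(TBSO)-3-(PMBO)drim-7-en-11-yl]oxy}coumarin
Conditions: 21, PPh3, DIAD, THF, 0 to 40 °C
Reagents that add atoms: none
Why: Mitsunobu etherification of the primary alcohol with the acidic phenol (SN2 at C11, no stereocentre involved) should form the aryl ether.

Step 15
Reactants: 22 silyl ether
Product: 23 7-{[(2S,3S,5S,9R,10R)-2-hydroxy-3-(PMBO)drim-7-en-11-yl]oxy}coumarin
Conditions: HF·pyridine, THF/pyridine, 0 °C to rt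
Reagents that add atoms: none
Why: Fluoride-mediated cleavage of the silyl ether under mildly acidic conditions should spare the PMB ether, the coumarin lactone and the trisubstituted alkene.

Step 16
Reactants: 23 C2 alcohol
Product: 24 7-{[(3S,5S,9R,10R)-3-(PMBO)-2-oxodrim-7-en-11-yl]oxy}coumarin
Conditions: Dess–Martin periodinane, NaHCO3, CH2Cl2, rt
Reagents that add atoms: none
Why: Dess–Martin oxidation of the secondary alcohol gives the C2 ketone, and the equatorial C3 alkoxy group is the stable epimer, so the neighbouring centre is not at risk.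

Step 17
Reactants: 24 PMB ether
Product: 25 7-{[(3S,5S,9R,10R)-3-hydroxy-2-oxodrim-7-en-11-yl]oxy}coumarin
Conditions: DDQ, CH2Cl2/pH 7 phosphate buffer, 0 °C to rt
Reagents that add atoms: none
Why: Oxidative PMB cleavage by DDQ (oxidation of the electron-rich benzyl ether and hydrolysis of the resulting oxocarbenium ion) should free the C3 hydroxyl while the electron-poor coumarin ether is untouched.

Step 18
Reactants: 25 ketol, 26 angelic acid
Product: 28 CNP0111364.1, via angelic 2,4,6-trichlorobenzoic anhydride 27 (not isolated)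
Conditions: 26, 2,4,6-Cl3C6H2COCl, Et3N, toluene, rt; then 25, toluene, 80 °C
Reagents that add atoms: 2,4,6-trichlorobenzoyl chloride, O=C(Cl)c1c(Cl)cc(Cl)cc1Cl (in 27 only)
Why: Yamaguchi-type esterification through the mixed anhydride, run without DMAP, should acylate the ketol hydroxyl at the less hindered angeloyl carbonyl and keep the (Z)-alkene from isomerising to the tiglate.

Compound list

1 | (S)-pantolactone [(3S)-3-hydroxy-4,4-dimethyloxolan-2-one] | CC1(C)COC(=O)[C@H]1O | starting material
2 | (2S)-3,3-dimethylbutane-1,2,4-triol | O[C@@H](C(C)(C)CO)CO | intermediate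
3 | [(2S,4S)-2-(4-methoxyphenyl)-5,5-dimethyl-1,3-dioxan-4-yl]methanol | OC[C@H]1O[C@@H](c2ccc(OC)cc2)OCC1(C)C | intermediate
4 | (2S,4S)-2-(4-methoxyphenyl)-5,5-dimethyl-1,3-dioxane-4-carbaldehyde | O=C[C@H]1O[C@@H](c2ccc(OC)cc2)OCC1(C)C | intermediate
5 | allylbis[(1R,2S,3R,5R)-2,6,6-trimethylbicyclo[3.1.1]heptan-3-yl]borane (B-allyldiisopinocampheylborane, (+)-α-pinene series; commercial as a solution or made from the corresponding B-methoxyborane and allylmagnesium bromide) | C=CCB([C@@H]1C[C@@H]2C[C@H]([C@H]1C)C2(C)C)[C@@H]1C[C@@H]2C[C@H]([C@H]1C)C2(C)C | starting material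
6 | (1S)-1-[(2S,4S)-2-(4-methoxyphenyl)-5,5-dimethyl-1,3-dioxan-4-yl]but-3-en-1-ol | C=CC[C@H](O)[C@H]1O[C@@H](c2ccc(OC)cc2)OCC1(C)C | intermediate
7 | tert-butyldimethylsilyl ether of 6 | C=CC[C@H](O[Si](C)(C)C(C)(C)C)[C@H]1O[C@@H](c2ccc(OC)cc2)OCC1(C)C | intermediate
8 | (4S)-4-(tert-butyldimethylsilyloxy)-4-[(2S,4S)-2-(4-methoxyphenyl)-5,5-dimethyl-1,3-dioxan-4-yl]butan-2-one | CC(=O)C[C@H](O[Si](C)(C)C(C)(C)C)[C@H]1O[C@@H](c2ccc(OC)cc2)OCC1(C)C | intermediate
9 | but-2-en-2-ylmagnesium bromide (1-methyl-1-propenylmagnesium bromide, E/Z mixture) | CC=C(C)[Mg]Br | starting material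
10 | (6S)-6-(tert-butyldimethylsilyloxy)-6-[(2S,4S)-2-(4-methoxyphenyl)-5,5-dimethyl-1,3-dioxan-4-yl]-3,4-dimethylhex-2-en-4-ol (mixture at C4 of the chain and at the alkene) | CC=C(C)C(C)(O)C[C@H](O[Si](C)(C)C(C)(C)C)[C@H]1O[C@@H](c2ccc(OC)cc2)OCC1(C)C | intermediate
11 | (3S,4S)-4-(TBSO)-3-(PMBO)-2,2,6,7-tetramethylnon-7-ene-1,6-diol | CC=C(C)C(C)(O)C[C@H](O[Si](C)(C)C(C)(C)C)[C@@H](OCc1ccc(OC)cc1)C(C)(C)CO | intermediate
12 | (3S,4S)-4-(TBSO)-6-hydroxy-3-(PMBO)-2,2,6,7-tetramethylnon-7-enal | CC=C(C)C(C)(O)C[C@H](O[Si](C)(C)C(C)(C)C)[C@@H](OCc1ccc(OC)cc1)C(C)(C)C=O | intermediate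
13 | (triphenylphosphoranylidene)acetaldehyde | O=CC=P(c1ccccc1)(c1ccccc1)c1ccccc1 | starting material
14 | (2E,5S,6S)-6-(TBSO)-8-hydroxy-5-(PMBO)-4,4,8,9-tetramethylundeca-2,9-dienal | CC=C(C)C(C)(O)C[C@H](O[Si](C)(C)C(C)(C)C)[C@@H](OCc1ccc(OC)cc1)C(C)(C)/C=C/C=O | intermediate
15 | [(6S,7S,9E)-6-(TBSO)-7-(PMBO)-3,4,8,8-tetramethyl-11-oxoundeca-3,9-dien-2-yl]triphenylphosphonium bromide (mixture at C8 and at the C9=C10 alkene) | CC(C(C)=C(C)C[C@H](O[Si](C)(C)C(C)(C)C)[C@@H](OCc1ccc(OC)cc1)C(C)(C)/C=C/C=O)[P+](c1ccccc1)(c1ccccc1)c1ccccc1.[Br-] | intermediate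
16 | allylic ylide of 15 (ylide carbon C8) | CC(=P(c1ccccc1)(c1ccccc1)c1ccccc1)C(C)=C(C)C[C@H](O[Si](C)(C)C(C)(C)C)[C@@H](OCc1ccc(OC)cc1)C(C)(C)/C=C/C=O | intermediate (not isolated)
17 | ring A ylide aldehyde: cyclohexane with C10 quaternary (methyl, 3-(triphenylphosphoranylidene)but-1-en-2-yl), C5 bearing CH2CHO, 2-OTBS, 3-OPMB | COc1ccc(CO[C@@H]2[C@@H](O[Si](C)(C)C(C)(C)C)C[C@@](C)(C(=C)C(C)=P(c3ccccc3)(c3ccccc3)c3ccccc3)[C@H](CC=O)C2(C)C)cc1 | intermediate (not isolated)
18 | (2S,3S,5S,10R)-2-(tert-butyldimethylsilyloxy)-3-(4-methoxybenzyloxy)drima-7,9(11)-diene | COc1ccc(CO[C@@H]2[C@@H](O[Si](C)(C)C(C)(C)C)C[C@@]3(C)C(=C)C(C)=CC[C@@H]3C2(C)C)cc1 | intermediate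
19 | B-[(2S,3S,5S,9R,10S)-2-(TBSO)-3-(PMBO)drim-7-en-11-yl]-9-borabicyclo[3.3.1]nonane | COc1ccc(CO[C@@H]2[C@@H](O[Si](C)(C)C(C)(C)C)C[C@@]3(C)[C@H](CB4C5CCCC4CCC5)C(C)=CC[C@@H]3C2(C)C)cc1 | intermediate (not isolated)
20 | (2S,3S,5S,9R,10R)-2-(tert-butyldimethylsilyloxy)-3-(4-methoxybenzyloxy)drim-7-en-11-ol | COc1ccc(CO[C@@H]2[C@@H](O[Si](C)(C)C(C)(C)C)C[C@@]3(C)[C@H](CO)C(C)=CC[C@@H]3C2(C)C)cc1 | intermediate
21 | umbelliferone (7-hydroxy-2H-chromen-2-one) | O=c1ccc2ccc(O)cc2o1 | starting material
22 | 7-{[(2S,3S,5S,9R,10R)-2-(TBSO)-3-(PMBO)drim-7-en-11-yl]oxy}-2H-chromen-2-one | COc1ccc(CO[C@@H]2[C@@H](O[Si](C)(C)C(C)(C)C)C[C@@]3(C)[C@H](COc4ccc5ccc(=O)oc5c4)C(C)=CC[C@@H]3C2(C)C)cc1 | intermediate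
23 | 7-{[(2S,3S,5S,9R,10R)-2-hydroxy-3-(PMBO)drim-7-en-11-yl]oxy}-2H-chromen-2-one | COc1ccc(CO[C@@H]2[C@@H](O)C[C@@]3(C)[C@H](COc4ccc5ccc(=O)oc5c4)C(C)=CC[C@@H]3C2(C)C)cc1 | intermediate
24 | 7-{[(3S,5S,9R,10R)-3-(PMBO)-2-oxodrim-7-en-11-yl]oxy}-2H-chromen-2-one | COc1ccc(CO[C@@H]2C(=O)C[C@@]3(C)[C@H](COc4ccc5ccc(=O)oc5c4)C(C)=CC[C@@H]3C2(C)C)cc1 | intermediate
25 | 7-{[(3S,5S,9R,10R)-3-hydroxy-2-oxodrim-7-en-11-yl]oxy}-2H-chromen-2-one | O[C@@H]1C(=O)C[C@@]2(C)[C@H](COc3ccc4ccc(=O)oc4c3)C(C)=CC[C@@H]2C1(C)C | intermediate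
26 | angelic acid [(2Z)-2-methylbut-2-enoic acid] | C/C=C(/C)C(=O)O | starting material
27 | angelic 2,4,6-trichlorobenzoic anhydride | C/C=C(/C)C(=O)OC(=O)c1c(Cl)cc(Cl)cc1Cl | intermediate (not isolated)
28 | CNP0111364.1: (3S,5S,9R,10R)-2-oxo-11-[(2-oxo-2H-chromen-7-yl)oxy]drim-7-en-3-yl (2Z)-2-methylbut-2-enoate | C/C=C(/C)C(=O)O[C@@H]1C(=O)C[C@@]2(C)[C@H](COc3ccc4ccc(=O)oc4c3)C(C)=CC[C@@H]2C1(C)C | target

Total step count: 18
Longest linear sequence: 18 steps (1 to 28)

Steps most likely to fail

1. Step 12 (bears the label "Proposed new method:"). What may go wrong: the fully substituted γ-carbon of the ylide may add too slowly to the hindered C5, so that intermolecular α-olefination (oligomers) or ylide decomposition wins; the proton relay from C11 may fail; or facial selectivity in the ring A closure may be poor. The fallback uses known reactions only, sets out from 14 and comes back at 18. Palladium-catalysed allylic silylation of the tertiary allylic alcohol of 14 with hexamethyldisilane [Pd(BF4)2(MeCN)4, DMSO/MeOH] should give the transposed C8 allylsilane F1. Intramolecular Hosomi–Sakurai conjugate allylation (EtAlCl2, CH2Cl2, −78 °C) then forms C5–C10 through the same chair and gives the ring A aldehyde F2, which carries a but-2-en-2-yl group on C10. A type 2 intramolecular carbonyl-ene reaction (Me2AlCl, CH2Cl2, −78 to 0 °C) forms C7–C8 and the exocyclic C9=C11 alkene, giving the C7 homoallylic alcohol F3. Dehydration towards the allylic C8 hydrogen (Burgess reagent, toluene, 60 °C) gives diene 18.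

2. Step 11. What may go wrong: the allyl cation may lose a proton to give dienes before PPh3 captures it at the hindered secondary terminus, or the acid may attack the enal or the silyl ether. The fallback sets out from 14 and comes back at 15, replacing acid-mediated ionisation by a neutral two-stage activation. SN2′ bromination (PBr3, pyridine, Et2O, −20 °C) should give the transposed secondary allylic bromide F4, which is quaternised with PPh3 (MeCN, rt) to 15.

3. Step 14. What may go wrong: displacement at the β-branched C11 oxyphosphonium centre may be slow, with return of the alcohol or alkylation of the reduced azodicarboxylate. The fallback sets out from 20 and comes back at 22 with no new intermediate. It changes the bond-forming event from alkylation of the phenol to aryl C–O coupling: palladium-catalysed etherification of 20 with 7-bromocoumarin (Pd2(dba)3, t-BuBrettPhos, Cs2CO3, toluene, 90 °C).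

Further compounds
F1 | step 12 | C8 allylsilane: (2E,5S,6S)-6-(TBSO)-5-(PMBO)-4,4,8,9-tetramethyl-10-(trimethylsilyl)undeca-2,8-dienal | C[Si](C)(C)C(C)C(C)=C(C)C[C@H](O[Si](C)(C)C(C)(C)C)[C@@H](OCc1ccc(OC)cc1)C(C)(C)/C=C/C=O
F2 | step 12 | ring A aldehyde with a but-2-en-2-yl group on C10 (2-OTBS, 3-OPMB, C5 bearing CH2CHO) | COc1ccc(CO[C@@H]2[C@@H](O[Si](C)(C)C(C)(C)C)C[C@@](C)(C(C)=CC)[C@H](CC=O)C2(C)C)cc1
F3 | step 12 | (2S,3S,5S,10R)-2-(TBSO)-3-(PMBO)drim-9(11)-en-7-ol (mixture at C7 and C8) | COc1ccc(CO[C@@H]2[C@@H](O[Si](C)(C)C(C)(C)C)C[C@@]3(C)C(=C)C(C)C(O)C[C@@H]3C2(C)C)cc1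
F4 | step 11 | secondary allylic bromide: (2E,5S,6S)-10-bromo-6-(TBSO)-5-(PMBO)-4,4,8,9-tetramethylundeca-2,8-dienal | CC(Br)C(C)=C(C)C[C@H](O[Si](C)(C)C(C)(C)C)[C@@H](OCc1ccc(OC)cc1)C(C)(C)/C=C/C=O
F0 | step 14 | none | none
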